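The carboxyl unit of the α-methylene-γ-butyrolactone (ring O–C6–C7–C11–C12, germacrane numbering) is excised as carbon dioxide. C6 is allylic to the C4=C5 alkene of the ten-membered ring and C11 is vinylic, so the precursor carries C11 as an alkenyl boronate and C6 as an allylic phosphate. In one flask, copper-catalysed carboxylation joins C11 to CO2 and palladium-catalysed allylic substitution closes the lactone O–C6 bond with net retention. The precursor is an acyclic, fully oxygenated trienyl boronate made by a borylative allene–aldehyde coupling and a Nozaki–Hiyama–Kishi union. Ring-closing metathesis, epoxidation and desilylation then complete the target.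

Key step: step 15

Remark: germacrane numbering is used throughout (C1–C10 ring; C11, C12, C13 the acrylate unit with C12 the carbonyl; C14 on C10; C15 on C4); the 1,10-epoxide of the target is the cis isomer that a (Z)-C1=C10 alkene delivers.

Step 1
Reactants: 1 buta-2,3-dien-1-ol
Product: 2 1-[(buta-2,3-dien-1-yloxy)methyl]-4-methoxybenzene
Conditions: NaH, 4-methoxybenzyl chloride, Bu4NI (cat.), THF, 0 to 25 °C
Reagents that add atoms: 4-methoxybenzyl chloride COc1ccc(CCl)cc1
Why: Williamson etherification of the primary allenic alkoxide masks O6 as an oxidatively removable ether; no stereocentre is involved.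

Step 2
Reactants: 3 3-methylbut-3-en-1-ol
Product: 4 3-methylbut-3-enal
Conditions: Dess–Martin periodinane, NaHCO3, CH2Cl2, 0 °C; solution used directly
Reagents that add atoms: none
Why: Buffered Dess–Martin oxidation should give the β,γ-unsaturated aldehyde without migration of the alkene into conjugation, and the solution is used at once.

Step 3
Reactants: 2 1-[(buta-2,3-dien-1-yloxy)methyl]-4-methoxybenzene; 4 3-methylbut-3-enal
Product: 5 (2S,3R)-1-[(4-methoxyphenyl)methoxy]-5-methyl-2-[1-(4,4,5,5-tetramethyl-1,3,2-dioxaborolan-2-yl)ethenyl]hex-5-en-3-ol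
Conditions: CuCl (5 mol %), (S,S)-Ph-BPE (6 mol %), NaOtBu (10 mol %), B2pin2 (1.1 equiv), THF, 22 °C; aq. NH4Cl
Reagents that add atoms: bis(pinacolato)diboron CC1(C)OB(OC1(C)C)B1OC(C)(C)C(C)(C)O1
Why: In this copper-catalysed borylative allene–aldehyde coupling Cu–Bpin adds across the terminal C=C of the allene with boron on the central carbon, and the resulting (Z)-2-boryl-allylcopper adds through its substituted γ-carbon to the aldehyde in a chair transition state, which should set C7 and C8 syn, the bisphosphine (its enantiomer chosen accordingly) fixing the absolute sense as 7S,8R.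

Step 4
Reactants: 5 (2S,3R)-1-[(4-methoxyphenyl)methoxy]-5-methyl-2-[1-(4,4,5,5-tetramethyl-1,3,2-dioxaborolan-2-yl)ethenyl]hex-5-en-3-ol
Product: 6 (2S,3R)-1-[(4-methoxyphenyl)methoxy]-5-methyl-2-[1-(4,4,5,5-tetramethyl-1,3,2-dioxaborolan-2-yl)ethenyl]hex-5-en-3-yl (2Z)-2-methylbut-2-enoate
Conditions: angelic acid, 2,4,6-trichlorobenzoyl chloride, Et3N, toluene, 25 °C; then 5, 80 °C
Reagents that add atoms: angelic acid C/C=C(/C)C(=O)O
Why: Yamaguchi esterification through the mixed 2,4,6-trichlorobenzoic anhydride acylates the hindered C8 alcohol without a nucleophilic catalyst that would isomerise the angelate to the tiglate; C8 is not touched.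

Step 5
Reactants: 6 (2S,3R)-1-[(4-methoxyphenyl)methoxy]-5-methyl-2-[1-(4,4,5,5-tetramethyl-1,3,2-dioxaborolan-2-yl)ethenyl]hex-5-en-3-yl (2Z)-2-methylbut-2-enoate
Product: 7 (2S,3R)-1-hydroxy-5-methyl-2-[1-(4,4,5,5-tetramethyl-1,3,2-dioxaborolan-2-yl)ethenyl]hex-5-en-3-yl (2Z)-2-methylbut-2-enoate
Conditions: DDQ, CH2Cl2/pH 7 buffer, 0 °C
Reagents that add atoms: none
Why: Oxidative cleavage of the 4-methoxybenzyl ether by DDQ under neutral conditions should free the C6 hydroxyl without affecting the alkenyl boronate, the angelate or the isolated alkene.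

Step 6
Reactants: 7 (2S,3R)-1-hydroxy-5-methyl-2-[1-(4,4,5,5-tetramethyl-1,3,2-dioxaborolan-2-yl)ethenyl]hex-5-en-3-yl (2Z)-2-methylbut-2-enoate
Product: 8 (2R,3R)-5-methyl-1-oxo-2-[1-(4,4,5,5-tetramethyl-1,3,2-dioxaborolan-2-yl)ethenyl]hex-5-en-3-yl (2Z)-2-methylbut-2-enoate
Conditions: Dess–Martin periodinane, NaHCO3, CH2Cl2, 0 °C; used directly
Reagents that add atoms: none
Why: Buffered Dess–Martin oxidation gives the C6 aldehyde under non-basic conditions, so that neither epimerisation at C7 nor β-elimination of the angelate should occur.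

Step 7
Reactants: 9 3-(trimethylsilyl)prop-2-ynal
Product: 10 (3S)-1-(trimethylsilyl)hex-5-en-1-yn-3-ol
Conditions: allyltributylstannane, (S)-BINOL (10 mol %), Ti(OiPr)4 (10 mol %), 4 Å molecular sieves, CH2Cl2, −20 °C
Reagents that add atoms: allyltributylstannane C=CC[Sn](CCCC)(CCCC)CCCC
Why: In this Keck asymmetric allylation the (S)-BINOL–titanium complex activates the ynal and directs the allylstannane to one carbonyl face, which should give the (S)-carbinol that becomes C3.

Step 8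
Reactants: 10 (3S)-1-(trimethylsilyl)hex-5-en-1-yn-3-ol
Product: 11 (3S)-hex-5-en-1-yn-3-ol
Conditions: K2CO3, MeOH, 25 °C
Reagents that add atoms: none
Why: Methanolysis of the alkynyl C–Si bond frees the terminal alkyne needed for carbometalation and leaves the carbinol centre untouched.

Step 9
Reactants: 11 (3S)-hex-5-en-1-yn-3-ol
Product: 13 (1E,3S)-2-{[dimethyl(propan-2-yloxy)silyl]methyl}-1-iodohexa-1,5-dien-3-ol, via alkenylmagnesium chelate 12 (not isolated)
Conditions: (iPrO)Me2SiCH2MgCl (3 equiv), CuI (10 mol %), THF, 0 to 25 °C; then I2 (1.0 equiv), −78 °C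
Reagents that add atoms: [(isopropoxydimethylsilyl)methyl]magnesium chloride CC(C)O[Si](C)(C)C[Mg]Cl; iodine II
Why: Copper-catalysed anti-carbomagnesiation of the magnesium propargylic alkoxide places the silylmethyl group on the internal alkyne carbon and magnesium on the terminal carbon cis to the carbinol carbon in a five-membered chelate, and iodinolysis with retention gives the alkenyl iodide with iodine cis to C3, which fixes the later C4=C5 geometry.

Step 10
Reactants: 13 (1E,3S)-2-{[dimethyl(propan-2-yloxy)silyl]methyl}-1-iodohexa-1,5-dien-3-ol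
Product: 14 (3S)-2-[(Z)-iodomethylidene]hex-5-ene-1,3-diol
Conditions: H2O2 (30 %), KF, KHCO3, THF/MeOH, 25 °C
Reagents that add atoms: hydrogen peroxide OO
Why: Tamao oxidation converts the allylic C–Si bond of the alkoxysilane into C–OH with retention and without allylic transposition, which reveals the C15 hydroxyl.

Step 11
Reactants: 14 (3S)-2-[(Z)-iodomethylidene]hex-5-ene-1,3-diol
Product: 15 (3S)-1-[(tert-butyldimethylsilyl)oxy]-2-[(Z)-iodomethylidene]hex-5-en-3-ol
Conditions: TBSCl (1.05 equiv), imidazole, CH2Cl2, −20 °C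
Reagents that add atoms: tert-butyldimethylsilyl chloride CC(C)(C)[Si](C)(C)Cl
Why: The primary allylic hydroxyl should be silylated selectively over the more hindered secondary one at low temperature.

Step 12
Reactants: 15 (3S)-1-[(tert-butyldimethylsilyl)oxy]-2-[(Z)-iodomethylidene]hex-5-en-3-ol
Product: 16 (3S)-1-[(tert-butyldimethylsilyl)oxy]-2-[(Z)-iodomethylidene]hex-5-en-3-yl acetate
Conditions: Ac2O, pyridine, DMAP (cat.), CH2Cl2, 0 °C
Reagents that add atoms: acetic anhydride CC(=O)OC(C)=O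
Why: Acetylation of the remaining secondary alcohol installs the C3 acetate of the target with no change at C3.

Step 13
Reactants: 16 (3S)-1-[(tert-butyldimethylsilyl)oxy]-2-[(Z)-iodomethylidene]hex-5-en-3-yl acetate; 8 (2R,3R)-5-methyl-1-oxo-2-[1-(4,4,5,5-tetramethyl-1,3,2-dioxaborolan-2-yl)ethenyl]hex-5-en-3-yl (2Z)-2-methylbut-2-enoate
Product: 17 (4S,5Z,7R,8S,9R)-4-acetoxy-5-{[(tert-butyldimethylsilyl)oxy]methyl}-7-hydroxy-11-methyl-8-[1-(4,4,5,5-tetramethyl-1,3,2-dioxaborolan-2-yl)ethenyl]dodeca-1,5,11-trien-9-yl (2Z)-2-methylbut-2-enoate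
Conditions: CrCl2 (4 equiv), NiCl2 (2 mol %), chiral oxazoline–sulfonamide ligand N-[2-(4-isopropyl-4,5-dihydro-1,3-oxazol-2-yl)-6-methylphenyl]methanesulfonamide (enantiomer selected for 6R), Et3N, THF, 25 °C
Reagents that add atoms: none
Why: In this Nozaki–Hiyama–Kishi coupling nickel-mediated oxidative addition to the alkenyl iodide with retention of geometry, transmetalation to chromium and addition to the aldehyde tolerate the boronate, the esters and the silyl ether, and the chiral sulfonamide–chromium complex should set C6 as R by reagent control, any C6 epimer being removed by chromatography.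

Step 14
Reactants: 17 (4S,5Z,7R,8S,9R)-4-acetoxy-5-{[(tert-butyldimethylsilyl)oxy]methyl}-7-hydroxy-11-methyl-8-[1-(4,4,5,5-tetramethyl-1,3,2-dioxaborolan-2-yl)ethenyl]dodeca-1,5,11-trien-9-yl (2Z)-2-methylbut-2-enoate
Product: 18 (4S,5Z,7R,8R,9R)-4-acetoxy-5-{[(tert-butyldimethylsilyl)oxy]methyl}-7-[(diethoxyphosphoryl)oxy]-11-methyl-8-[1-(4,4,5,5-tetramethyl-1,3,2-dioxaborolan-2-yl)ethenyl]dodeca-1,5,11-trien-9-yl (2Z)-2-methylbut-2-enoate
Conditions: ClP(O)(OEt)2, pyridine, DMAP (cat.), CH2Cl2, 0 °C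
Reagents that add atoms: diethyl chlorophosphate CCOP(=O)(Cl)OCC
Why: Phosphorylation at oxygen leaves the C6 configuration unchanged and gives an allylic leaving group that zerovalent palladium ionises far more readily than the C3 acetate.

Step 15
Reactants: 18 (4S,5Z,7R,8R,9R)-4-acetoxy-5-{[(tert-butyldimethylsilyl)oxy]methyl}-7-[(diethoxyphosphoryl)oxy]-11-methyl-8-[1-(4,4,5,5-tetramethyl-1,3,2-dioxaborolan-2-yl)ethenyl]dodeca-1,5,11-trien-9-yl (2Z)-2-methylbut-2-enoate
Product: 20 (4R,5R)-5-[(1Z,3S)-3-acetoxy-2-{[(tert-butyldimethylsilyl)oxy]methyl}hexa-1,5-dien-1-yl]-3-methylidene-4-[(1R)-3-methyl-1-{[(2Z)-2-methylbut-2-enoyl]oxy}but-3-en-1-yl]oxolan-2-one, via potassium acrylate 19 (not isolated)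
Conditions: KOtBu (1.05 equiv), THF, 0 °C; IPrCuCl (chloro[1,3-bis(2,6-diisopropylphenyl)imidazol-2-ylidene]copper, 10 mol %), CO2 (1 atm), 50 °C; then Pd(PPh3)4 (5 mol %), 25 °C, same flask
Reagents that add atoms: carbon dioxide O=C=O
Why: The tert-butoxide ate complex of the alkenyl boronate transmetalates to the carbene–copper catalyst and the alkenylcopper inserts CO2, forming the C11–C12 bond as potassium acrylate 19; zerovalent palladium then ionises the allylic phosphate with inversion to an η3-allyl spanning C4–C5–C6, and the carboxylate oxygen attacks C6 from the face opposite palladium to form the O–C6 bond. The closest known reaction types are the copper-catalysed carboxylation of alkenylboronic esters with CO2 and the intramolecular Tsuji–Trost lactonisation of an allylic phosphate by a carboxylate, run here in one flask. The γ-lactone closes in the 5-exo mode onto the C6 terminus of the allyl unit, whereas attack at C4 would need a seven-membered ring and a fully substituted carbon. C6 is the only stereocentre made, and its configuration follows from the (6R) phosphate by double inversion (net retention), which places H6 trans to H7 as in the target. The step needs chemoselectivity for the phosphate over the C3 allylic acetate (secured by the much better leaving group), retention of the (Z)-C4=C5 geometry (the anti-substituted allyl should be trapped intramolecularly faster than it isomerises through a tertiary η1-palladium species) and CO2 capture ahead of alkenyl–allyl coupling (the intramolecular couplings would be 3-exo or 5-endo closures, and palladium is added only after CO2 uptake).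

Step 16
Reactants: 20 (4R,5R)-5-[(1Z,3S)-3-acetoxy-2-{[(tert-butyldimethylsilyl)oxy]methyl}hexa-1,5-dien-1-yl]-3-methylidene-4-[(1R)-3-methyl-1-{[(2Z)-2-methylbut-2-enoyl]oxy}but-3-en-1-yl]oxolan-2-one
Product: 21 (1(10)Z,3S,4Z,6R,7R,8R)-3-acetoxy-15-[(tert-butyldimethylsilyl)oxy]-8-{[(2Z)-2-methylbut-2-enoyl]oxy}germacra-1(10),4,11(13)-trien-12,6-olide
Conditions: second-generation Grubbs catalyst (10 mol %), 1,4-benzoquinone (20 mol %), toluene (1 mM), 80 °C
Reagents that add atoms: none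
Why: Ring-closing metathesis between the monosubstituted C1 alkene and the 1,1-disubstituted C10 alkene closes the ten-membered ring, the trans-lactone and the (Z)-C4=C5 alkene pre-organising the chain, the medium ring being expected to favour the (Z)-C1=C10 alkene, and the acrylate and angelate alkenes being too electron-poor and hindered to compete.

Step 17
Reactants: 21 (1(10)Z,3S,4Z,6R,7R,8R)-3-acetoxy-15-[(tert-butyldimethylsilyl)oxy]-8-{[(2Z)-2-methylbut-2-enoyl]oxy}germacra-1(10),4,11(13)-trien-12,6-olide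
Product: 22 (1R,3S,4Z,6R,7R,8R,10S)-3-acetoxy-15-[(tert-butyldimethylsilyl)oxy]-1,10-epoxy-8-{[(2Z)-2-methylbut-2-enoyl]oxy}germacra-4,11(13)-dien-12,6-olide
Conditions: mCPBA, NaHCO3, CH2Cl2, 0 °C
Reagents that add atoms: 3-chloroperoxybenzoic acid OOC(=O)c1cccc(Cl)c1
Why: Prilezhaev epoxidation should take the electron-rich C1=C10 alkene in preference to the C4=C5 alkene flanked by three allylic C–O bonds and to the two conjugated alkenes, syn addition to the (Z)-alkene giving the cis-epoxide and attack on the exposed outer face of the ring being expected to give the (1R,10S) isomer.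

Step 18
Reactants: 22 (1R,3S,4Z,6R,7R,8R,10S)-3-acetoxy-15-[(tert-butyldimethylsilyl)oxy]-1,10-epoxy-8-{[(2Z)-2-methylbut-2-enoyl]oxy}germacra-4,11(13)-dien-12,6-olide
Product: 23 (1R,3S,4Z,6R,7R,8R,10S)-3-acetoxy-1,10-epoxy-15-hydroxy-8-{[(2Z)-2-methylbut-2-enoyl]oxy}germacra-4,11(13)-dien-12,6-olide
Conditions: HF·pyridine, pyridine, THF, 0 °C
Reagents that add atoms: none
Why: Pyridine-buffered HF·pyridine should cleave the primary allylic silyl ether while the epoxide, the esters and the α-methylene lactone survive, and the mildly acidic medium avoids migration of the acetyl group from O3 to O15.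

Compound list
1 | buta-2,3-dien-1-ol | C=C=CCO | starting material
2 | 1-[(buta-2,3-dien-1-yloxy)methyl]-4-methoxybenzene | C=C=CCOCc1ccc(OC)cc1 | intermediate
3 | 3-methylbut-3-en-1-ol | C=C(C)CCO | starting material
4 | 3-methylbut-3-enal | C=C(C)CC=O | intermediate
5 | (2S,3R)-1-[(4-methoxyphenyl)methoxy]-5-methyl-2-[1-(4,4,5,5-tetramethyl-1,3,2-dioxaborolan-2-yl)ethenyl]hex-5-en-3-ol | COc1ccc(COC[C@H](C(=C)B2OC(C)(C)C(C)(C)O2)[C@H](O)CC(C)=C)cc1 | intermediate
6 | (2S,3R)-1-[(4-methoxyphenyl)methoxy]-5-methyl-2-[1-(4,4,5,5-tetramethyl-1,3,2-dioxaborolan-2-yl)ethenyl]hex-5-en-3-yl (2Z)-2-methylbut-2-enoate | COc1ccc(COC[C@H](C(=C)B2OC(C)(C)C(C)(C)O2)[C@H](OC(=O)/C(C)=C\C)CC(C)=C)cc1 | intermediate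
7 | (2S,3R)-1-hydroxy-5-methyl-2-[1-(4,4,5,5-tetramethyl-1,3,2-dioxaborolan-2-yl)ethenyl]hex-5-en-3-yl (2Z)-2-methylbut-2-enoate | OC[C@H](C(=C)B1OC(C)(C)C(C)(C)O1)[C@H](OC(=O)/C(C)=C\C)CC(C)=C | intermediate
8 | (2R,3R)-5-methyl-1-oxo-2-[1-(4,4,5,5-tetramethyl-1,3,2-dioxaborolan-2-yl)ethenyl]hex-5-en-3-yl (2Z)-2-methylbut-2-enoate | O=C[C@H](C(=C)B1OC(C)(C)C(C)(C)O1)[C@H](OC(=O)/C(C)=C\C)CC(C)=C | intermediate
9 | 3-(trimethylsilyl)prop-2-ynal | C[Si](C)(C)C#CC=O | starting material
10 | (3S)-1-(trimethylsilyl)hex-5-en-1-yn-3-ol | C[Si](C)(C)C#C[C@@H](O)CC=C | intermediate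
11 | (3S)-hex-5-en-1-yn-3-ol | C#C[C@@H](O)CC=C | intermediate
12 | alkenylmagnesium chelate: chloromagnesium alkoxide of (1E,3S)-1-(chloromagnesio)-2-{[dimethyl(propan-2-yloxy)silyl]methyl}hexa-1,5-dien-3-ol | Cl[Mg]/C=C(/C[Si](C)(C)OC(C)C)[C@@H](O[Mg]Cl)CC=C | intermediate
13 | (1E,3S)-2-{[dimethyl(propan-2-yloxy)silyl]methyl}-1-iodohexa-1,5-dien-3-ol | I/C=C(/C[Si](C)(C)OC(C)C)[C@@H](O)CC=C | intermediate
14 | (3S)-2-[(Z)-iodomethylidene]hex-5-ene-1,3-diol | I/C=C(/CO)[C@@H](O)CC=C | intermediate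
15 | (3S)-1-[(tert-butyldimethylsilyl)oxy]-2-[(Z)-iodomethylidene]hex-5-en-3-ol | I/C=C(/CO[Si](C)(C)C(C)(C)C)[C@@H](O)CC=C | intermediate
16 | (3S)-1-[(tert-butyldimethylsilyl)oxy]-2-[(Z)-iodomethylidene]hex-5-en-3-yl acetate | I/C=C(/CO[Si](C)(C)C(C)(C)C)[C@@H](OC(C)=O)CC=C | intermediate
17 | (4S,5Z,7R,8S,9R)-4-acetoxy-5-{[(tert-butyldimethylsilyl)oxy]methyl}-7-hydroxy-11-methyl-8-[1-(4,4,5,5-tetramethyl-1,3,2-dioxaborolan-2-yl)ethenyl]dodeca-1,5,11-trien-9-yl (2Z)-2-methylbut-2-enoate | C=C(B1OC(C)(C)C(C)(C)O1)[C@@H]([C@H](O)/C=C(/CO[Si](C)(C)C(C)(C)C)[C@@H](OC(C)=O)CC=C)[C@H](OC(=O)/C(C)=C\C)CC(C)=C | intermediate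
18 | (4S,5Z,7R,8R,9R)-4-acetoxy-5-{[(tert-butyldimethylsilyl)oxy]methyl}-7-[(diethoxyphosphoryl)oxy]-11-methyl-8-[1-(4,4,5,5-tetramethyl-1,3,2-dioxaborolan-2-yl)ethenyl]dodeca-1,5,11-trien-9-yl (2Z)-2-methylbut-2-enoate | C=C(B1OC(C)(C)C(C)(C)O1)[C@@H]([C@H](OP(=O)(OCC)OCC)/C=C(/CO[Si](C)(C)C(C)(C)C)[C@@H](OC(C)=O)CC=C)[C@H](OC(=O)/C(C)=C\C)CC(C)=C | intermediate
19 | potassium acrylate: potassium 2-substituted prop-2-enoate formed from 18 by replacement of the boryl group with CO2K (same configuration) | C=C(C(=O)[O-])[C@@H]([C@H](OP(=O)(OCC)OCC)/C=C(/CO[Si](C)(C)C(C)(C)C)[C@@H](OC(C)=O)CC=C)[C@H](OC(=O)/C(C)=C\C)CC(C)=C.[K+] | intermediate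
20 | (4R,5R)-5-[(1Z,3S)-3-acetoxy-2-{[(tert-butyldimethylsilyl)oxy]methyl}hexa-1,5-dien-1-yl]-3-methylidene-4-[(1R)-3-methyl-1-{[(2Z)-2-methylbut-2-enoyl]oxy}but-3-en-1-yl]oxolan-2-one | C=C1C(=O)O[C@H](/C=C(/CO[Si](C)(C)C(C)(C)C)[C@@H](OC(C)=O)CC=C)[C@H]1[C@H](OC(=O)/C(C)=C\C)CC(C)=C | intermediate
21 | (1(10)Z,3S,4Z,6R,7R,8R)-3-acetoxy-15-[(tert-butyldimethylsilyl)oxy]-8-{[(2Z)-2-methylbut-2-enoyl]oxy}germacra-1(10),4,11(13)-trien-12,6-olide | C=C1C(=O)O[C@@H]2/C=C(/CO[Si](C)(C)C(C)(C)C)[C@@H](OC(C)=O)C/C=C(C)\C[C@@H](OC(=O)/C(C)=C\C)[C@@H]12 | intermediate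
22 | (1R,3S,4Z,6R,7R,8R,10S)-3-acetoxy-15-[(tert-butyldimethylsilyl)oxy]-1,10-epoxy-8-{[(2Z)-2-methylbut-2-enoyl]oxy}germacra-4,11(13)-dien-12,6-olide | C=C1C(=O)O[C@@H]2/C=C(/CO[Si](C)(C)C(C)(C)C)[C@@H](OC(C)=O)C[C@H]3O[C@@]3(C)C[C@@H](OC(=O)/C(C)=C\C)[C@@H]12 | intermediate
23 | (1R,3S,4Z,6R,7R,8R,10S)-3-acetoxy-1,10-epoxy-15-hydroxy-8-{[(2Z)-2-methylbut-2-enoyl]oxy}germacra-4,11(13)-dien-12,6-olide | C=C1C(=O)O[C@@H]2/C=C(/CO)[C@@H](OC(C)=O)C[C@H]3O[C@@]3(C)C[C@@H](OC(=O)/C(C)=C\C)[C@@H]12 | target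

Total step count: 18. Longest linear sequence: 12 steps (steps 7 to 18, from 9).

Steps most likely to fail

Step 15. The alkenyl–allyl coupling or β-hydride elimination of the η3-allyl palladium intermediate may outrun C–O closure, and boron-to-copper transmetalation of the α-branched boronate may be sluggish. The fallback replaces the palladium-mediated double inversion by a direct SN2 inversion; it sets out from 8 and 16 and returns to the route at 20. The union of 8 and 16 is run as in step 13 but with the antipodal sulfonamide ligand, which should give the 6-epi alcohol F1; phosphorylation as in step 14 gives the 6-epi phosphate F2. Copper-catalysed carboxylation (KOtBu, IPrCuCl, CO2, THF, 50 °C) gives the potassium acrylate F3, and, without palladium, addition of 18-crown-6 and DMF and warming to 60 °C should let the carboxylate displace the allylic phosphate with inversion to give 20.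

Step 3. Base-induced migration of the alkene of aldehyde 4 into conjugation, β-alkoxide loss from the allylcopper, or erosion of the syn selectivity by allylcopper isomerisation may occur. The fallback uses auxiliary-controlled aldol chemistry; it sets out from 4 and returns to the route at 5. Aldehyde 4 is added to the dibutylboron enolate of (4S)-4-benzyl-3-{3-[(4-methoxyphenyl)methoxy]propanoyl}-1,3-oxazolidin-2-one (Bu2BOTf, iPr2NEt, CH2Cl2, −78 °C; Evans syn aldol) to give the aldol adduct F4. Transamidation (MeNHOMe·HCl, AlMe3) gives the Weinreb amide F5, silylation (TESOTf, 2,6-lutidine) the silyl ether F6, and MeMgBr the methyl ketone F7. Kinetic enolisation on the methyl side (KHMDS, PhNTf2, −78 °C) gives the enol triflate F8, Miyaura borylation (PdCl2(PPh3)2, PPh3, KOPh, B2pin2, toluene, 50 °C) the alkenyl boronate F9, and PPTS in MeOH removes the silyl group to give 5.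

Step 16. Oligomerisation and poor control of the C1=C10 geometry may attend closure of a strained ten-membered ring to a trisubstituted alkene on the rigid lactone. The fallback closes the carbocycle before the lactone; it sets out from 17 and returns to the route at 21. Ring-closing metathesis of the more flexible 17 (second-generation Grubbs catalyst, toluene, 1 mM, 80 °C) gives the macrocyclic alcohol F10, phosphorylation as in step 14 gives the macrocyclic phosphate F11, and the conditions of step 15 convert it through the potassium acrylate F12 into 21.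

Further compounds
F1 | step 15 | (4S,5Z,7S,8S,9R)-4-acetoxy-5-{[(tert-butyldimethylsilyl)oxy]methyl}-7-hydroxy-11-methyl-8-[1-(4,4,5,5-tetramethyl-1,3,2-dioxaborolan-2-yl)ethenyl]dodeca-1,5,11-trien-9-yl (2Z)-2-methylbut-2-enoate (6-epi alcohol) | C=C(B1OC(C)(C)C(C)(C)O1)[C@@H]([C@@H](O)/C=C(/CO[Si](C)(C)C(C)(C)C)[C@@H](OC(C)=O)CC=C)[C@H](OC(=O)/C(C)=C\C)CC(C)=C
F2 | step 15 | (4S,5Z,7S,8R,9R)-4-acetoxy-5-{[(tert-butyldimethylsilyl)oxy]methyl}-7-[(diethoxyphosphoryl)oxy]-11-methyl-8-[1-(4,4,5,5-tetramethyl-1,3,2-dioxaborolan-2-yl)ethenyl]dodeca-1,5,11-trien-9-yl (2Z)-2-methylbut-2-enoate (6-epi phosphate) | C=C(B1OC(C)(C)C(C)(C)O1)[C@@H]([C@@H](OP(=O)(OCC)OCC)/C=C(/CO[Si](C)(C)C(C)(C)C)[C@@H](OC(C)=O)CC=C)[C@H](OC(=O)/C(C)=C\C)CC(C)=C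
F3 | step 15 | potassium acrylate derived from F2 by replacement of the boryl group with CO2K | C=C(C(=O)[O-])[C@@H]([C@@H](OP(=O)(OCC)OCC)/C=C(/CO[Si](C)(C)C(C)(C)C)[C@@H](OC(C)=O)CC=C)[C@H](OC(=O)/C(C)=C\C)CC(C)=C.[K+]
F4 | step 3 | (4S)-4-benzyl-3-[(2S,3R)-3-hydroxy-2-{[(4-methoxyphenyl)methoxy]methyl}-5-methylhex-5-enoyl]-1,3-oxazolidin-2-one | COc1ccc(COC[C@H](C(=O)N2[C@@H](Cc3ccccc3)COC2=O)[C@H](O)CC(C)=C)cc1
F5 | step 3 | (2S,3R)-3-hydroxy-N-methoxy-2-{[(4-methoxyphenyl)methoxy]methyl}-N,5-dimethylhex-5-enamide | COc1ccc(COC[C@H](C(=O)N(C)OC)[C@H](O)CC(C)=C)cc1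
F6 | step 3 | (2S,3R)-N-methoxy-2-{[(4-methoxyphenyl)methoxy]methyl}-N,5-dimethyl-3-[(triethylsilyl)oxy]hex-5-enamide | COc1ccc(COC[C@H](C(=O)N(C)OC)[C@H](O[Si](CC)(CC)CC)CC(C)=C)cc1
F7 | step 3 | (3S,4R)-3-{[(4-methoxyphenyl)methoxy]methyl}-6-methyl-4-[(triethylsilyl)oxy]hept-6-en-2-one | COc1ccc(COC[C@H](C(C)=O)[C@H](O[Si](CC)(CC)CC)CC(C)=C)cc1
F8 | step 3 | (3S,4R)-3-{[(4-methoxyphenyl)methoxy]methyl}-6-methyl-4-[(triethylsilyl)oxy]hepta-1,6-dien-2-yl trifluoromethanesulfonate | COc1ccc(COC[C@H](C(=C)OS(=O)(=O)C(F)(F)F)[C@H](O[Si](CC)(CC)CC)CC(C)=C)cc1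
F9 | step 3 | triethyl{[(2S,3R)-1-[(4-methoxyphenyl)methoxy]-5-methyl-2-[1-(4,4,5,5-tetramethyl-1,3,2-dioxaborolan-2-yl)ethenyl]hex-5-en-3-yl]oxy}silane | COc1ccc(COC[C@H](C(=C)B2OC(C)(C)C(C)(C)O2)[C@H](O[Si](CC)(CC)CC)CC(C)=C)cc1
F10 | step 16 | macrocyclic alcohol: (1(10)Z,3S,4Z,6R,7S,8R)-3-acetoxy-15-[(tert-butyldimethylsilyl)oxy]-6-hydroxy-8-{[(2Z)-2-methylbut-2-enoyl]oxy}-11-(4,4,5,5-tetramethyl-1,3,2-dioxaborolan-2-yl)-12-norgermacra-1(10),4,11(13)-triene | O[C@@H]1/C=C(/CO[Si](C)(C)C(C)(C)C)[C@@H](OC(C)=O)C/C=C(C)\C[C@@H](OC(=O)/C(C)=C\C)[C@H]1C(=C)B1OC(C)(C)C(C)(C)O1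
F11 | step 16 | macrocyclic phosphate: 6-O-diethylphosphate of F10 | CCOP(=O)(OCC)O[C@@H]1/C=C(/CO[Si](C)(C)C(C)(C)C)[C@@H](OC(C)=O)C/C=C(C)\C[C@@H](OC(=O)/C(C)=C\C)[C@H]1C(=C)B1OC(C)(C)C(C)(C)O1
F12 | step 16 | potassium acrylate derived from F11 by replacement of the boryl group with CO2K | CCOP(=O)(OCC)O[C@@H]1/C=C(/CO[Si](C)(C)C(C)(C)C)[C@@H](OC(C)=O)C/C=C(C)\C[C@@H](OC(=O)/C(C)=C\C)[C@H]1C(=C)C(=O)[O-].[K+]
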